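I decide to carry one quantity through these flasks: the crossover concentration Q*, the amount of Q at which L forms as fast as G and E together.

| setting | winter | midnight | autumn | ash | maple | oak |
|---|---|---|---|---|---|---|
| Z | 0.20 M | 0.20 M | 0.30 M | 0.20 M | 0.20 M | 0.20 M |
| X | 0.20 M | 0.20 M | 0.30 M | 0.20 M | 0.20 M | 0.20 M |
| Q | 0.30 M | 0.45 M | 0.60 M | 0.600 M | 0.600 M | 0.600 M |
| temperature | 62 °C | 79 °C | 62 °C | 55 °C | 70 °C | 85 °C |
| remark | run made earlier | run made earlier | run made earlier |  |  |  |
| time |  |  |  | 25 h | 25 h | 25 h |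

| run | time / h | G / % | E / % | L / % |
|---|---|---|---|---|
| winter | 2.00 | 0 | 1 | 3 |
| winter | 6.00 | 1 | 1 | 2 |
| winter | 12.0 | 4 | 4 | 5 |
| winter | 20.0 | 8 | 3 | 15 |
| winter | 25.0 | 9 | 4 | 18 |
| midnight | 0.667 | 4 | 0 | 0 |
| midnight | 1.33 | 7 | 3 | 7 |
| midnight | 2.50 | 4 | 2 | 8 |
| midnight | 4.00 | 6 | 5 | 16 |
| midnight | 8.00 | 17 | 11 | 26 |
| autumn | 5.00 | 1 | 2 | 2 |
| autumn | 10.0 | 3 | 6 | 6 |
| autumn | 15.0 | 13 | 3 | 6 |
| autumn | 20.0 | 11 | 7 | 13 |
| autumn | 25.0 | 19 | 9 | 17 |

(readings scatter by 2 percentage points)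

* which flask leads in share of G in all that became G or E or L ("all alike" within 1.5 percentage points) (ash / maple / oak / all alike)
* share of G in all that became G or E or L, ash
* share of G in all that became G or E or L, maple
* share of G in all that became G or E or L, oak

- Q is single-handed; Z and X are mirror images of each other, charged as a racemate, each of them at the stated concentration
- the handed part of Q does not stay in what it makes, so the products of the two hands are mirror images too

If L forms without Q and G and E each take one Q, then at one temperature L/(G+E) times the charged Q is free of Q. The last readings give 0.415 M for winter, 0.364 M for autumn and 0.418 M for midnight. Within the scatter I take the crossover concentration as their mean, 0.399 M. At 0.600 M of Q, the share reaching G or E is then Q/(Q+Q*), or 60.0%.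

Z and X compete for Q, a kinetic resolution. At the last winter reading, G holds 69.2% of G+E, so my reckoned ceiling for the asked share is 41.6%. For the floor, I let G keep half of G+E, since the charges are equal and the last readings favour G. If Q lost one unit for each Z and X charged, the floor would be 16.7%. But in my reckoning L takes no Q, so at full conversion Q stands near 0.360 M, and the floor rises to 23.7%. I put ash, the coldest, near the ceiling and the hotter two lower.

The forecast gives ash 40%, maple 34% and oak 28%, inside my bracket, with ash leading, and it expects that “the G/E ratio falls toward the limit set by competition with L”.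

Ash gives 47.8%, maple 35.0% and oak 33.8%, so ash leads, and it stands above my ceiling.

    Q + Z → G (k = 0.00110 M⁻¹ min⁻¹, Ea = 84.0 kJ mol⁻¹)
    Z ⇌ D (K = 0.290, k = 6.70 × 10⁻⁴ min⁻¹, Ea = 124 kJ mol⁻¹, ΔH = −47.0 kJ mol⁻¹)
    Q + X → E (k = 5.50 × 10⁻⁴ M⁻¹ min⁻¹, Ea = 80.0 kJ mol⁻¹)
    D → L (k = 0.00520 min⁻¹, Ea = 101 kJ mol⁻¹)
    X ⇌ D (K = 0.290, k = 6.70 × 10⁻⁴ min⁻¹, Ea = 124 kJ mol⁻¹, ΔH = −47.0 kJ mol⁻¹)
    (constants at 70 °C)

In ash at 25.0 h, D, a species formed on the way to L, still holds 4.89%, beside 5.39% of L. Counting D with L and using the charged Q, ash has Q* = 0.387 M, close to my 0.399 M. The neighbour flask, ash with 0.36 M of Q, holds 5.13% of D, and the same count gives it Q* = 0.388 M.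

All runs are calculated from invented constants.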